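The readings are simulated from invented constants; scatter was added.

| setting | zeta | flask |
|---|---|---|
| left-handed substrate | 2 mM | 2.0 mM |
| right-handed substrate | 2 mM | 2.0 mM |
| partner | 6 mM | 4.00 mM |
| remark | run made earlier |  |
| time |  | 10 min |

- zeta (time / s: left-handed substrate / %, left-handed product / %): 10.0: 28.4, 22.3; 25.0: 18.4, 38.1; 40.0: 15.3, 47.6; 60.0: 12.9, 56.0; 90.0: 11.0, 64.7; 120: 9.4, 70.5

(standard deviation of a reading: 0.3 percentage points)

- partner is single-handed; left-handed substrate and right-handed substrate are mirror images of each other, charged as a racemate, each of them at the stated concentration
- what was read earlier has a scatter of 0.3 percentage points, one standard deviation
- what has gone into achiral form counts as reacted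
- the reaction counts as stopped when no species that holds the left-handed substrate and right-handed substrate together changes by six tenths of a point or more over the second half of the time
- the handed part of partner does not stay in what it makes, so the products of the two hands are mirror images too

- at 10 min, what has stopped the reaction, if anything has (forward and back rates have come level / it is still moving / the partner has run out first / all of the left-handed substrate has reacted)
- how much of the left-handed substrate and right-handed substrate together has reacted by 10 min
- how much left-handed product there is at 10 min, in percent of the left-handed substrate and right-handed substrate together charged
- how much right-handed substrate there is at 10 min, in percent of the left-handed substrate and right-handed substrate together charged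

Left-handed product beyond 50.0% is impossible if the left-handed substrate of a racemate reacts by itself, yet the zeta run reads 70.5% at 120 s. With the 9.4% of left-handed substrate still there, the left-handed pool stands 30 percentage points above that line. So you add a second process: right-handed substrate crosses through the achiral form, a dynamic kinetic resolution. The ceiling then moves to what the partner can pay for, 100% in the asked flask, whose partner matches the substrates mole for mole.

Third comes the clock. Take the gain in left-handed product over the last zeta interval, and divide it by the mean [left-handed substrate] and by the partner charged less the product formed. That gives my reading of 5.75 /M/s, which carries the scatter of two readings.

Now use the symmetric case as zero. In the asked flask I assume [left-handed substrate] = [right-handed substrate], [partner] equal to the remaining substrate, and a left-handed product that does not run back. The remaining substrate then falls to half in the pair time, the reciprocal of that constant times the charged [left-handed substrate], 1.45 min. The share left after a time is the pair time over the pair time plus that time. My reckoning leaves 22.5% at 5.00 min and 12.7% at 10 min, so it has this flask still moving, with 87.3% reacted, which I read as left-handed product, and 6.33% right-handed substrate.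

The forecast says forward and back rates have come level, with conversion 71% (66% to 78%), left-handed product 68% (58% to 72%) and right-handed substrate 15.5% (11% to 19%). Its ground: “Relaxation takes about 100 s, so it should be essentially level by 10 min.” My reckoning differs from it on the ending and on each number.

The flask gives: it is still moving, 84.6% reacted, 80.9% left-handed product, 7.95% right-handed substrate.

    partner + left-handed substrate → left-handed product (k = 11.3 /M/s)
    partner + right-handed substrate → right-handed product (k = 0.308 /M/s)
    left-handed substrate ⇌ achiral form (K = 0.0970, k = 0.0414 /s)
    right-handed substrate ⇌ achiral form (K = 0.0970, k = 0.0414 /s)
    partner ⇌ dormant form (K = 1.20, k = 0.00687 /s)

The pair time left 12.7% of the two substrates where this flask holds 15.4%. For the same flask read at 2.5 min it leaves 36.7% against a simulated 35.1%. In the asked flask at 0.794 min, right-handed substrate entered the achiral form 83 times as fast as it formed right-handed product, counting the forward step alone. At 10.0 min the asked flask holds 7.43% left-handed substrate, 7.95% right-handed substrate and 2.96% right-handed product.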